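**Strategy.** The route rests on cutting the lactone ring (O1′, C2′, C3′, C4′, C5′) between C4′, which carries the methyl group, and C5′, the carbinol carbon bound to the fully substituted C2 of the chromanone. Since C2 bears no hydrogen, C5′ can be a non-enolisable aldehyde, and a (Z)-β-metallated crotonate brings C2′ to C4′: one Nozaki–Hiyama–Kishi operation forms the C4′–C5′ bond and lets the new alkoxide close the five-membered ring as a butenolide. Its precursor is an enantioenriched 2-formylchromanone-2-carboxylate together with ethyl (Z)-3-iodobut-2-enoate. Hydrogenation then sets C4′, the bromide and the stannane of one monomer are joined at C6, and one lactone is opened.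

Key step: step 6

Remarks on the chemistry:
- Locants: chromanone atoms are unprimed; lactone atoms are O1′, C2′ (C=O), C3′ (CH2), C4′ (CH–CH3), C5′ (CH–O). Compound names use ordinary substituent numbering.
- The enantiomer of the phenyl bis(oxazoline) ligand is chosen so that its CuI complex delivers the (S)-configured adduct 9.
- Assumption: in the fallback to step 6 the (S,S)-tartrate crotylboronate is taken as the reagent that gives the (1R) carbinol.
- Ethyl (Z)-3-iodobut-2-enoate is taken as commercially available.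
- Bromide 17 is divided into two portions: one is stannylated in step 10, the other is kept as the coupling partner for step 11.

**Step 1**
Reactants: 1 1-(2,6-dihydroxyphenyl)ethan-1-one; 2 dimethyl oxalate
Product: 4 methyl 5-hydroxy-4-oxo-4H-chromene-2-carboxylate, via diketo ester 3 (not isolated)
Conditions: NaOMe, MeOH, 65 °C; then conc. HCl, MeOH, 65 °C
Reagents that add atoms: none
Why: Claisen condensation of the methyl ketone with the oxalate, followed by acid-catalysed cyclodehydration of the diketo ester onto a phenol, should give the chromone ester; no stereocenter is formed.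

**Step 2**
Reactants: 4 methyl 5-hydroxy-4-oxo-4H-chromene-2-carboxylate
Product: 5 methyl 5-(benzyloxy)-4-oxo-4H-chromene-2-carboxylate
Conditions: BnBr, K2CO3, DMF, 60 °C
Reagents that add atoms: benzyl bromide, BrCc1ccccc1
Why: Williamson etherification masks the chelated phenol so that it cannot quench the copper acetylide or the organochromium reagent later.

**Step 3**
Reactants: 5 methyl 5-(benzyloxy)-4-oxo-4H-chromene-2-carboxylate; 6 ethynyltrimethylsilane
Product: 9 methyl (S)-5-(benzyloxy)-2-ethynyl-4-oxochromane-2-carboxylate, via benzopyrylium triflate 7 (not isolated), via silyl enol ether 8 (not isolated)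
Conditions: CuI (10 mol %), 2,2′-(propane-2,2-diyl)bis(4-phenyl-4,5-dihydrooxazole) (12 mol %; the ligand antipode that gives the (S) adduct), TBSOTf, iPr2NEt, toluene, −78 to −40 °C; then TBAF, AcOH, THF, 0 °C
Reagents that add atoms: none
Why: Catalytic enantioselective alkynylation of a benzopyrylium ion: the silyl triflate turns the chromone into the 4-siloxybenzopyrylium ion, the ligand-bound copper acetylide adds to C2 and sets the quaternary centre as (S) under catalyst control, and buffered fluoride removes both silyl groups.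

**Step 4**
Reactants: 9 methyl (S)-5-(benzyloxy)-2-ethynyl-4-oxochromane-2-carboxylate
Product: 10 methyl (S)-5-(benzyloxy)-2-ethenyl-4-oxochromane-2-carboxylate
Conditions: H2 (1 atm), Pd/CaCO3 poisoned with Pb(OAc)2, quinoline, EtOAc, 23 °C
Reagents that add atoms: none
Why: Lindlar semihydrogenation should stop at the alkene and leave the benzyl ether, the ketone and the quaternary C2 untouched.

**Step 5**
Reactants: 10 methyl (S)-5-(benzyloxy)-2-ethenyl-4-oxochromane-2-carboxylate
Product: 11 methyl (S)-5-(benzyloxy)-2-formyl-4-oxochromane-2-carboxylate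
Conditions: O3, CH2Cl2, −78 °C; then Me2S, −78 to 23 °C; used crude
Reagents that add atoms: ozone, [O-][O+]=O
Why: Ozonolysis with reductive work-up cleaves the terminal alkene far faster than the acyl-deactivated arene; C2 is quaternary, so the aldehyde cannot epimerise.

**Step 6 (key step)**
Reactants: 11 methyl (S)-5-(benzyloxy)-2-formyl-4-oxochromane-2-carboxylate; 12 ethyl (Z)-3-iodobut-2-enoate
Product: 14 methyl (S)-5-(benzyloxy)-2-[(R)-3-methyl-5-oxo-2,5-dihydrofuran-2-yl]-4-oxochromane-2-carboxylate, via chromium alkoxide 13 (not isolated)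
Conditions: CrCl2 (4 equiv), NiCl2 (2 mol %), DMF, 23 °C; aq. NH4Cl; then PPTS (cat.), CH2Cl2, 23 °C
Reagents that add atoms: none
Why: Nozaki–Hiyama–Kishi coupling with lactonisation in the same flask: zerovalent nickel (from NiCl2 and CrCl2) inserts into the C–I bond of 12 and hands the alkenyl group to trivalent chromium with retention of the (Z) geometry, and this alkenylchromium adds through C4′ to the aldehyde carbon C5′ of 11 in preference to the aryl ketone and the esters. The chromium alkoxide 13 then attacks the cis-disposed ethyl ester and expels ethoxide, so the butenolide ring closes by a 5-exo-trig acyl substitution (O1′ onto C2′) directly after the C4′–C5′ bond has formed. The closest known reaction type is the one-pot butenolide synthesis from (Z)-3-iodoenoates and aldehydes under CrCl2/NiCl2. The new stereocenter C5′ is controlled by the adjacent quaternary C2 in a polar Felkin–Anh sense: the aryl ether oxygen stands anti to the incoming alkenyl group, which passes the planar CO2Me group and not the ring methylene C3, and this should lead to (R) at C5′. The step needs aldehyde-over-ketone chemoselectivity (secured by the organochromium reagent), retention of the (Z) geometry (secured by stereospecific insertion and transmetallation) and facial selectivity, for which only the substrate bias is available, so a minor C5′ epimer would be removed by chromatography.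

**Step 7**
Reactants: 14 methyl (S)-5-(benzyloxy)-2-[(R)-3-methyl-5-oxo-2,5-dihydrofuran-2-yl]-4-oxochromane-2-carboxylate
Product: 15 methyl (S)-5-hydroxy-2-[(2R,3S)-3-methyl-5-oxotetrahydrofuran-2-yl]-4-oxochromane-2-carboxylate
Conditions: H2 (1 atm), Pd/C, EtOAc, 23 °C
Reagents that add atoms: none
Why: Heterogeneous catalytic hydrogenation delivers H2 to the butenolide face opposite the bulky chromanyl group on C5′, which should place the methyl group cis to it and make C4′ (S); the same conditions hydrogenolyse the benzyl ether.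

**Step 8**
Reactants: 15 methyl (S)-5-hydroxy-2-[(2R,3S)-3-methyl-5-oxotetrahydrofuran-2-yl]-4-oxochromane-2-carboxylate
Product: 16 methyl (S)-6-bromo-5-hydroxy-2-[(2R,3S)-3-methyl-5-oxotetrahydrofuran-2-yl]-4-oxochromane-2-carboxylate
Conditions: NBS (1.0 equiv), iPr2NH (cat.), CH2Cl2, −78 to 0 °C
Reagents that add atoms: N-bromosuccinimide, O=C1CCC(=O)N1Br
Why: Amine-mediated electrophilic ortho-bromination of a phenol: C6 is ortho to the hydrogen-bonded phenol and para to the ring oxygen, and the amine-bound bromine is delivered next to the OH group.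

**Step 9**
Reactants: 16 methyl (S)-6-bromo-5-hydroxy-2-[(2R,3S)-3-methyl-5-oxotetrahydrofuran-2-yl]-4-oxochromane-2-carboxylate
Product: 17 methyl (S)-6-bromo-5-(methoxymethoxy)-2-[(2R,3S)-3-methyl-5-oxotetrahydrofuran-2-yl]-4-oxochromane-2-carboxylate
Conditions: MOMCl, iPr2NEt, CH2Cl2, 0 to 40 °C
Reagents that add atoms: chloromethyl methyl ether, COCCl
Why: O-alkylation to the MOM acetal protects the phenol for the two organometallic steps under conditions mild enough not to open the chromanone by retro-oxa-Michael reaction.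

**Step 10**
Reactants: 17 methyl (S)-6-bromo-5-(methoxymethoxy)-2-[(2R,3S)-3-methyl-5-oxotetrahydrofuran-2-yl]-4-oxochromane-2-carboxylate
Product: 18 methyl (S)-5-(methoxymethoxy)-2-[(2R,3S)-3-methyl-5-oxotetrahydrofuran-2-yl]-4-oxo-6-(trimethylstannyl)chromane-2-carboxylate
Conditions: (Me3Sn)2, Pd(PPh3)4 (10 mol %), toluene, 100 °C
Reagents that add atoms: hexamethylditin, C[Sn](C)(C)[Sn](C)(C)C
Why: Palladium-catalysed stannylation (oxidative addition of zerovalent palladium, transmetallation with the distannane, reductive elimination) runs without base, which spares the base-sensitive quaternary chromanone and the lactone.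

**Step 11**
Reactants: 17 methyl (S)-6-bromo-5-(methoxymethoxy)-2-[(2R,3S)-3-methyl-5-oxotetrahydrofuran-2-yl]-4-oxochromane-2-carboxylate; 18 methyl (S)-5-(methoxymethoxy)-2-[(2R,3S)-3-methyl-5-oxotetrahydrofuran-2-yl]-4-oxo-6-(trimethylstannyl)chromane-2-carboxylate
Product: 19 dimethyl (2S,2′S)-5,5′-bis(methoxymethoxy)-2,2′-bis[(2R,3S)-3-methyl-5-oxotetrahydrofuran-2-yl]-4,4′-dioxo-[6,6′-bichromane]-2,2′-dicarboxylate
Conditions: Pd(PPh3)4 (10 mol %), CuI (20 mol %), DMF, 80 °C
Reagents that add atoms: none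
Why: Stille cross-coupling (oxidative addition of zerovalent palladium into the C–Br bond of 17, copper-assisted tin-to-palladium transmetallation of 18, reductive elimination) should form the C6–C6′ bond without base; both partners carry the same aryl unit, so any homocoupling leads to the same product 19, and a biaryl with only two ortho substituents should have no stable atropisomers.

**Step 12**
Reactants: 19 dimethyl (2S,2′S)-5,5′-bis(methoxymethoxy)-2,2′-bis[(2R,3S)-3-methyl-5-oxotetrahydrofuran-2-yl]-4,4′-dioxo-[6,6′-bichromane]-2,2′-dicarboxylate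
Product: 20 dimethyl (2S,2′S)-5,5′-dihydroxy-2,2′-bis[(2R,3S)-3-methyl-5-oxotetrahydrofuran-2-yl]-4,4′-dioxo-[6,6′-bichromane]-2,2′-dicarboxylate
Conditions: 3 M aq. HCl, MeCN, 50 °C
Reagents that add atoms: none
Why: Acid-catalysed acetal hydrolysis frees both phenols; acid leaves the methyl esters and the quaternary centres alone and keeps both lactones closed.

**Step 13**
Reactants: 20 dimethyl (2S,2′S)-5,5′-dihydroxy-2,2′-bis[(2R,3S)-3-methyl-5-oxotetrahydrofuran-2-yl]-4,4′-dioxo-[6,6′-bichromane]-2,2′-dicarboxylate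
Product: 21 (3S,4R)-4-hydroxy-4-[(2S,2′S)-5,5′-dihydroxy-2,2′-bis(methoxycarbonyl)-2′-[(2R,3S)-3-methyl-5-oxotetrahydrofuran-2-yl]-4,4′-dioxo-[6,6′-bichroman]-2-yl]-3-methylbutanoic acid (target)
Conditions: LiOH·H2O (3 equiv), THF/H2O, 0 °C, quenched at partial conversion; cold dilute HCl to pH 4; reversed-phase chromatography; recovered 20 recycled
Reagents that add atoms: lithium hydroxide, [Li+].[OH-]
Why: Saponification of one of two equivalent γ-lactones: the unhindered lactone carbonyl C2′ should be attacked much faster than the methyl esters on the quaternary C2, the two phenolates formed first lower the acidity at C3 and so disfavour retro-oxa-Michael opening, and the hindered C5′ alcohol should be slow to re-lactonise at pH 4 and 0 °C.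

**Compound list**
1 | 1-(2,6-dihydroxyphenyl)ethan-1-one | CC(=O)c1c(O)cccc1O | starting material
2 | dimethyl oxalate | COC(=O)C(=O)OC | starting material
3 | methyl 4-(2,6-dihydroxyphenyl)-2,4-dioxobutanoate (sodium enolate in the flask) | COC(=O)C(=O)CC(=O)c1c(O)cccc1O | intermediate (not isolated)
4 | methyl 5-hydroxy-4-oxo-4H-chromene-2-carboxylate | COC(=O)c1cc(=O)c2c(O)cccc2o1 | intermediate
5 | methyl 5-(benzyloxy)-4-oxo-4H-chromene-2-carboxylate | COC(=O)c1cc(=O)c2c(OCc3ccccc3)cccc2o1 | intermediate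
6 | ethynyltrimethylsilane | C#C[Si](C)(C)C | starting material
7 | 5-(benzyloxy)-4-[(tert-butyldimethylsilyl)oxy]-2-(methoxycarbonyl)chromenylium trifluoromethanesulfonate | COC(=O)c1cc(O[Si](C)(C)C(C)(C)C)c2c(OCc3ccccc3)cccc2[o+]1.[O-]S(=O)(=O)C(F)(F)F | intermediate (not isolated)
8 | methyl (S)-5-(benzyloxy)-4-[(tert-butyldimethylsilyl)oxy]-2-[(trimethylsilyl)ethynyl]-2H-chromene-2-carboxylate | COC(=O)[C@@]1(C#C[Si](C)(C)C)C=C(O[Si](C)(C)C(C)(C)C)c2c(OCc3ccccc3)cccc2O1 | intermediate (not isolated)
9 | methyl (S)-5-(benzyloxy)-2-ethynyl-4-oxochromane-2-carboxylate | O=C1C[C@@](C(=O)OC)(C#C)Oc2cccc(OCc3ccccc3)c12 | intermediate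
10 | methyl (S)-5-(benzyloxy)-2-ethenyl-4-oxochromane-2-carboxylate | O=C1C[C@@](C(=O)OC)(C=C)Oc2cccc(OCc3ccccc3)c12 | intermediate
11 | methyl (S)-5-(benzyloxy)-2-formyl-4-oxochromane-2-carboxylate | O=C1C[C@@](C(=O)OC)(C=O)Oc2cccc(OCc3ccccc3)c12 | intermediate
12 | ethyl (Z)-3-iodobut-2-enoate | CCOC(=O)/C=C(/C)I | starting material
13 | dichlorochromium alkoxide (trivalent chromium) of ethyl (2Z,4R)-4-[(S)-5-(benzyloxy)-2-(methoxycarbonyl)-4-oxochroman-2-yl]-4-hydroxy-3-methylbut-2-enoate | O=C1C[C@@](C(=O)OC)([C@H](O[Cr](Cl)Cl)/C(C)=C\C(=O)OCC)Oc2cccc(OCc3ccccc3)c12 | intermediate (not isolated)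
14 | methyl (S)-5-(benzyloxy)-2-[(R)-3-methyl-5-oxo-2,5-dihydrofuran-2-yl]-4-oxochromane-2-carboxylate | O=C1C[C@@](C(=O)OC)([C@@H]2OC(=O)C=C2C)Oc2cccc(OCc3ccccc3)c12 | intermediate
15 | methyl (S)-5-hydroxy-2-[(2R,3S)-3-methyl-5-oxotetrahydrofuran-2-yl]-4-oxochromane-2-carboxylate | O=C1C[C@@](C(=O)OC)([C@@H]2OC(=O)C[C@@H]2C)Oc2cccc(O)c12 | intermediate
16 | methyl (S)-6-bromo-5-hydroxy-2-[(2R,3S)-3-methyl-5-oxotetrahydrofuran-2-yl]-4-oxochromane-2-carboxylate | O=C1C[C@@](C(=O)OC)([C@@H]2OC(=O)C[C@@H]2C)Oc2ccc(Br)c(O)c12 | intermediate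
17 | methyl (S)-6-bromo-5-(methoxymethoxy)-2-[(2R,3S)-3-methyl-5-oxotetrahydrofuran-2-yl]-4-oxochromane-2-carboxylate | O=C1C[C@@](C(=O)OC)([C@@H]2OC(=O)C[C@@H]2C)Oc2ccc(Br)c(OCOC)c12 | intermediate
18 | methyl (S)-5-(methoxymethoxy)-2-[(2R,3S)-3-methyl-5-oxotetrahydrofuran-2-yl]-4-oxo-6-(trimethylstannyl)chromane-2-carboxylate | O=C1C[C@@](C(=O)OC)([C@@H]2OC(=O)C[C@@H]2C)Oc2ccc([Sn](C)(C)C)c(OCOC)c12 | intermediate
19 | dimethyl (2S,2′S)-5,5′-bis(methoxymethoxy)-2,2′-bis[(2R,3S)-3-methyl-5-oxotetrahydrofuran-2-yl]-4,4′-dioxo-[6,6′-bichromane]-2,2′-dicarboxylate | COC(=O)[C@@]1([C@@H]5OC(=O)C[C@@H]5C)CC(=O)c2c(ccc(-c3ccc4c(c3OCOC)C(=O)C[C@@](C(=O)OC)([C@@H]3OC(=O)C[C@@H]3C)O4)c2OCOC)O1 | intermediate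
20 | dimethyl (2S,2′S)-5,5′-dihydroxy-2,2′-bis[(2R,3S)-3-methyl-5-oxotetrahydrofuran-2-yl]-4,4′-dioxo-[6,6′-bichromane]-2,2′-dicarboxylate | COC(=O)[C@@]1([C@@H]5OC(=O)C[C@@H]5C)CC(=O)c2c(ccc(-c3ccc4c(c3O)C(=O)C[C@@](C(=O)OC)([C@@H]3OC(=O)C[C@@H]3C)O4)c2O)O1 | intermediate
21 | (3S,4R)-4-hydroxy-4-[(2S,2′S)-5,5′-dihydroxy-2,2′-bis(methoxycarbonyl)-2′-[(2R,3S)-3-methyl-5-oxotetrahydrofuran-2-yl]-4,4′-dioxo-[6,6′-bichroman]-2-yl]-3-methylbutanoic acid | COC(=O)[C@@]1([C@H](O)[C@@H](C)CC(=O)O)CC(=O)c2c(ccc(-c3ccc4c(c3O)C(=O)C[C@@](C(=O)OC)([C@@H]3OC(=O)C[C@@H]3C)O4)c2O)O1 | target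

**Totals.** 13 steps; the longest linear sequence is 13 steps (1 to 21).

**Steps most likely to fail, with fallbacks**

Step 6. The risks are poor facial selectivity at C5′ in the addition to the hindered aldehyde and loss of the formyl group by retro-Claisen cleavage under the Lewis-acidic chromium conditions. The fallback sets out from 11 and builds the C4′–C5′ bond under reagent control. Crotylboration with the diisopropyl (S,S)-tartrate ester of (Z)-but-2-enylboronic acid (4 Å sieves, toluene, −78 °C) should give the syn homoallylic alcohol methyl (S)-5-(benzyloxy)-2-[(1R,2S)-1-hydroxy-2-methylbut-3-en-1-yl]-4-oxochromane-2-carboxylate F1. Linear-selective hydroformylation (Rh(acac)(CO)2, Xantphos, CO/H2, THF, 60 °C) should give the lactol methyl (S)-5-(benzyloxy)-2-[(2R,3S)-5-hydroxy-3-methyltetrahydrofuran-2-yl]-4-oxochromane-2-carboxylate F2. Oxidation (PhI(OAc)2, TEMPO, CH2Cl2) should give the lactone methyl (S)-5-(benzyloxy)-2-[(2R,3S)-3-methyl-5-oxotetrahydrofuran-2-yl]-4-oxochromane-2-carboxylate F3. Hydrogenolysis (H2, Pd/C) comes back to the route at 15.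

Step 13. The risks are statistical over-hydrolysis of both lactones, competing saponification of a methyl ester, scrambling of C2 by base-induced ring opening, and re-lactonisation on acidification. The fallback sets out from 16 and differentiates the two halves before they are joined. LiOH (the phenolate forms first) opens the lactone, and BnBr in DMF caps both the carboxylate and the phenolate to give methyl (S)-5-(benzyloxy)-2-[(1R,2S)-4-(benzyloxy)-1-hydroxy-2-methyl-4-oxobutyl]-6-bromo-4-oxochromane-2-carboxylate F4. Benzyl chloroformate with N-methylimidazole blocks the hindered alcohol as its benzyl carbonate, methyl (S)-5-(benzyloxy)-2-[(1R,2S)-4-(benzyloxy)-1-{[(benzyloxy)carbonyl]oxy}-2-methyl-4-oxobutyl]-6-bromo-4-oxochromane-2-carboxylate F5. Base-free Stille coupling of F5 with stannane 18 (Pd(PPh3)4, CuI, DMF, 80 °C) should give the unsymmetrical biaryl, the 5-benzyl ether, benzyl ester and benzyl carbonate of the target bearing a 5′-MOM ether F6. Aqueous HCl in MeCN removes the MOM group while the masked hydroxy acid cannot lactonise, giving the 5′-phenol F7. Neutral hydrogenolysis (H2, Pd/C, EtOAc) removes the three benzyl-type groups and comes back at 21.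

Step 3. The risk is insufficient enantioselectivity of the copper-catalysed addition on a chromone that carries both a 2-ester and a peri-benzyloxy group. The fallback sets out from 5. The same addition of 6 without the chiral ligand (CuI, TBSOTf, iPr2NEt; then TBAF, AcOH) gives racemic material, which is resolved by preparative chromatography on a cellulose tris(3,5-dimethylphenylcarbamate) stationary phase. The (S)-enantiomer is 9 and rejoins the route there; the enantiomer methyl (R)-5-(benzyloxy)-2-ethynyl-4-oxochromane-2-carboxylate F8 is set aside.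

**Further compounds**
F1 | step 6 | methyl (S)-5-(benzyloxy)-2-[(1R,2S)-1-hydroxy-2-methylbut-3-en-1-yl]-4-oxochromane-2-carboxylate | O=C1C[C@@](C(=O)OC)([C@H](O)[C@@H](C)C=C)Oc2cccc(OCc3ccccc3)c12
F2 | step 6 | methyl (S)-5-(benzyloxy)-2-[(2R,3S)-5-hydroxy-3-methyltetrahydrofuran-2-yl]-4-oxochromane-2-carboxylate (both anomers) | O=C1C[C@@](C(=O)OC)([C@@H]2OC(O)C[C@@H]2C)Oc2cccc(OCc3ccccc3)c12
F3 | step 6 | methyl (S)-5-(benzyloxy)-2-[(2R,3S)-3-methyl-5-oxotetrahydrofuran-2-yl]-4-oxochromane-2-carboxylate | O=C1C[C@@](C(=O)OC)([C@@H]2OC(=O)C[C@@H]2C)Oc2cccc(OCc3ccccc3)c12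
F4 | step 13 | methyl (S)-5-(benzyloxy)-2-[(1R,2S)-4-(benzyloxy)-1-hydroxy-2-methyl-4-oxobutyl]-6-bromo-4-oxochromane-2-carboxylate | O=C1C[C@@](C(=O)OC)([C@H](O)[C@@H](C)CC(=O)OCc3ccccc3)Oc2ccc(Br)c(OCc3ccccc3)c12
F5 | step 13 | methyl (S)-5-(benzyloxy)-2-[(1R,2S)-4-(benzyloxy)-1-{[(benzyloxy)carbonyl]oxy}-2-methyl-4-oxobutyl]-6-bromo-4-oxochromane-2-carboxylate | O=C1C[C@@](C(=O)OC)([C@H](OC(=O)OCc3ccccc3)[C@@H](C)CC(=O)OCc3ccccc3)Oc2ccc(Br)c(OCc3ccccc3)c12
F6 | step 13 | dimethyl (2S,2′S)-5-(benzyloxy)-2-[(1R,2S)-4-(benzyloxy)-1-{[(benzyloxy)carbonyl]oxy}-2-methyl-4-oxobutyl]-5′-(methoxymethoxy)-2′-[(2R,3S)-3-methyl-5-oxotetrahydrofuran-2-yl]-4,4′-dioxo-[6,6′-bichromane]-2,2′-dicarboxylate | COC(=O)[C@@]1([C@H](OC(=O)OCc5ccccc5)[C@@H](C)CC(=O)OCc5ccccc5)CC(=O)c2c(ccc(-c3ccc4c(c3OCOC)C(=O)C[C@@](C(=O)OC)([C@@H]3OC(=O)C[C@@H]3C)O4)c2OCc6ccccc6)O1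
F7 | step 13 | dimethyl (2S,2′S)-5-(benzyloxy)-2-[(1R,2S)-4-(benzyloxy)-1-{[(benzyloxy)carbonyl]oxy}-2-methyl-4-oxobutyl]-5′-hydroxy-2′-[(2R,3S)-3-methyl-5-oxotetrahydrofuran-2-yl]-4,4′-dioxo-[6,6′-bichromane]-2,2′-dicarboxylate | COC(=O)[C@@]1([C@H](OC(=O)OCc5ccccc5)[C@@H](C)CC(=O)OCc5ccccc5)CC(=O)c2c(ccc(-c3ccc4c(c3O)C(=O)C[C@@](C(=O)OC)([C@@H]3OC(=O)C[C@@H]3C)O4)c2OCc6ccccc6)O1
F8 | step 3 | methyl (R)-5-(benzyloxy)-2-ethynyl-4-oxochromane-2-carboxylate | O=C1C[C@](C(=O)OC)(C#C)Oc2cccc(OCc3ccccc3)c12
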